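Everything rests on cutting the seven-membered ether ring at O1–C2 and rejoining C4 to C5a (1-benzoxepine numbering), which turns the benzoxepine into a vinylcyclopropane spiro-fused to a dearomatised phloroglucinol. The feature exploited is that O1, C2, C3(Me)=C4, C5, C5a and C9a make up a 2,5-dihydrooxepine while C5a sits between the oxygens on C6 and C9a, each able to serve as a ketone. Warming the racemic 1-isopropenylspiro[2.5]octadienone 5 should set off a [3,3] shift that forms O1–C2, breaks C5a–C4, closes the oxepine and regains the benzene ring in one operation. The C7 acyl chain is attached afterwards.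

Key step: step 4

Remark on the chemistry: 3 and 4 are drawn as the E isomers expected to predominate; any Z isomer can be carried along because both alkene geometries should lead to 6. Compound 5 is racemic and its only stereocentre disappears in step 4; the target has no stereocentre.

Step 1
Reactants: 1 phloroglucinol (benzene-1,3,5-triol); 2 2-methyl-2-vinyloxirane (racemic)
Product: 3 2-[(2E)-4-hydroxy-3-methylbut-2-en-1-yl]benzene-1,3,5-triol
Conditions: Pd(PPh3)4 (3 mol %), THF, 0 → 23 °C; 1 in threefold excess, 2 added slowly
Reagents that add atoms: none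
Why: Tsuji–Trost allylation with a vinyl epoxide: zerovalent palladium opens 2 to a π-allyl alkoxide that deprotonates 1, the carbon nucleophile attacks the unsubstituted allyl terminus (1,4-addition), O-allylation stays reversible under the catalyst and the excess of 1 should hold back a second allylation.

Step 2
Reactants: 3 2-[(2E)-4-hydroxy-3-methylbut-2-en-1-yl]benzene-1,3,5-triol
Product: 4 2-[(2E)-4-chloro-3-methylbut-2-en-1-yl]benzene-1,3,5-triol
Conditions: PPh3 (1.3 equiv), CCl4 (3 equiv), MeCN, 0 → 23 °C; used promptly
Reagents that add atoms: carbon tetrachloride, ClC(Cl)(Cl)Cl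
Why: Appel reaction: only the aliphatic hydroxyl forms an alkoxyphosphonium ion that chloride displaces in an SN2 manner, while phenols give no aryl chloride under these conditions.

Step 3
Reactants: 4 2-[(2E)-4-chloro-3-methylbut-2-en-1-yl]benzene-1,3,5-triol
Product: 5 6,8-dihydroxy-1-(prop-1-en-2-yl)spiro[2.5]octa-5,7-dien-4-one (racemic)
Conditions: KOt-Bu (2.05 equiv), t-BuOH/THF (1:2), 0.01 M, 0 °C; AcOH (1.1 equiv) quench, cold extraction, used at once as a cold solution
Reagents that add atoms: none
Why: Intramolecular dearomatising C-alkylation (Ar-3 spirocyclisation of a phenoxide, here in the 3-exo SN2' mode by which 1,3-diones and 1,4-dihalobut-2-enes give vinylcyclopropanes): in the hydrogen-bond-donating, non-nucleophilic alcohol the dianion of 4 should react through carbon, as phloroglucinol anions do in geminal C-alkylations, C5a lying directly over C4 in the perpendicular benzylic conformer, and the new C4 stereocentre forms without control (racemate) because step 4 removes it.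

Step 4
Reactants: 5 6,8-dihydroxy-1-(prop-1-en-2-yl)spiro[2.5]octa-5,7-dien-4-one (racemic)
Product: 6 3-methyl-2,5-dihydro-1-benzoxepine-6,8-diol
Conditions: degassed PhMe/THF (5:1), 0.01 M, 23 → 50 °C, base-washed glassware
Reagents that add atoms: none
Why: A concerted [3,3] sigmatropic shift (retro-Claisen, a 3-oxa-Cope process) should run through a boat-shaped six-centre transition state built from C9a=O, the strained C5a–C4 bond and the isopropenyl C3=C2, forming O1–C2 while C5a–C4 opens. The closest known reaction type is the retro-Claisen rearrangement of cis-2-vinylcyclopropyl ketones and spiro 2-vinylcyclopropane-1,3-diones to 2,5-dihydrooxepines, applied here to an enolised spiro trione, so that loss of ring strain plus the regained benzene ring should drive an otherwise balanced equilibrium fully to 6. The oxepine ring closes by sigmatropic expansion of the three-membered ring to the seven-membered one, which places the methyl on C3 and forces the C3=C4 alkene to be cis within the ring. No stereocentre is created and the racemic C4 centre of 5 vanishes. The step needs the concerted path to outpace heterolytic cyclopropane opening towards the five-membered 2-isopropenyl-2,3-dihydrobenzofuran, which the neutral, weakly polar, metal-ion-free medium and mild temperature are chosen to secure. No choice between oxygens arises, since C5a carries carbonyl-capable oxygens on both C6 and C9a, one always cis to the isopropenyl group and the two interchanged by keto–enol tautomerism.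

Step 5
Reactants: 6 3-methyl-2,5-dihydro-1-benzoxepine-6,8-diol
Product: 7 6,8-bis(methoxymethoxy)-3-methyl-2,5-dihydro-1-benzoxepine
Conditions: NaH (2.4 equiv), MOMCl (2.4 equiv), DMF, 0 °C
Reagents that add atoms: chloromethyl methyl ether (MOMCl), COCCl
Why: Williamson-type O-alkylation of the two sodium phenoxides by the reactive chloromethyl ether, under conditions that leave the allyl aryl ether and the alkene untouched.

Step 6
Reactants: 8 3-(3,4-dihydroxyphenyl)propanoic acid (dihydrocaffeic acid)
Product: 9 3-(3,4-dihydroxyphenyl)-N-methoxy-N-methylpropanamide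
Conditions: MeNHOMe·HCl, EDC·HCl, HOBt (cat.), N-methylmorpholine, DMF, 0 → 23 °C
Reagents that add atoms: N,O-dimethylhydroxylamine hydrochloride, CNOC.Cl
Why: Carbodiimide amide coupling in which the amine outcompetes the catechol hydroxyls for the active ester, so the catechol can be carried unprotected.

Step 7
Reactants: 9 3-(3,4-dihydroxyphenyl)-N-methoxy-N-methylpropanamide
Product: 10 3-[3,4-bis(methoxymethoxy)phenyl]-N-methoxy-N-methylpropanamide
Conditions: NaH (2.2 equiv), MOMCl (2.3 equiv), DMF, 0 °C
Reagents that add atoms: chloromethyl methyl ether (MOMCl), COCCl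
Why: Williamson-type O-alkylation of the catechol dianion, giving acetal protection that resists organolithium reagents and falls in the same final acid step as the other two ethers.

Step 8
Reactants: 7 6,8-bis(methoxymethoxy)-3-methyl-2,5-dihydro-1-benzoxepine; 10 3-[3,4-bis(methoxymethoxy)phenyl]-N-methoxy-N-methylpropanamide
Product: 12 3-[3,4-bis(methoxymethoxy)phenyl]-1-[6,8-bis(methoxymethoxy)-3-methyl-2,5-dihydro-1-benzoxepin-7-yl]propan-1-one, via [6,8-bis(methoxymethoxy)-3-methyl-2,5-dihydro-1-benzoxepin-7-yl]lithium 11 (not isolated)
Conditions: n-BuLi (1.05 equiv), THF, −20 → 0 °C; then 10, −78 → 0 °C; aq NH4Cl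
Reagents that add atoms: none
Why: Directed ortho-metalation followed by Weinreb ketone synthesis: C7–H lies between two methoxymethoxy groups that both bind lithium, which should favour it over C9–H (one such group) and over the C2 and C5 methylenes, and the aryllithium adds only once because the chelated adduct releases the ketone on work-up.

Step 9
Reactants: 12 3-[3,4-bis(methoxymethoxy)phenyl]-1-[6,8-bis(methoxymethoxy)-3-methyl-2,5-dihydro-1-benzoxepin-7-yl]propan-1-one
Product: 13 3-(3,4-dihydroxyphenyl)-1-(6,8-dihydroxy-3-methyl-2,5-dihydro-1-benzoxepin-7-yl)propan-1-one (CNP0203471.0)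
Conditions: 3 M aq HCl, MeOH, 40 °C
Reagents that add atoms: none
Why: Acid-catalysed acetal exchange of the four methoxymethyl ethers with methanol, the two beside the ketone being the most labile; dilute acid at mild temperature should spare the trisubstituted alkene and the allyl aryl ether, as it does prenylated phenols.

Compound list
1 | phloroglucinol (benzene-1,3,5-triol) | Oc1cc(O)cc(O)c1 | starting material
2 | 2-methyl-2-vinyloxirane (racemic) | CC1(C=C)CO1 | starting material
3 | 2-[(2E)-4-hydroxy-3-methylbut-2-en-1-yl]benzene-1,3,5-triol | OC/C(C)=C/Cc1c(O)cc(O)cc1O | intermediate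
4 | 2-[(2E)-4-chloro-3-methylbut-2-en-1-yl]benzene-1,3,5-triol | ClC/C(C)=C/Cc1c(O)cc(O)cc1O | intermediate
5 | 6,8-dihydroxy-1-(prop-1-en-2-yl)spiro[2.5]octa-5,7-dien-4-one (racemic) | C=C(C)C1CC12C(=O)C=C(O)C=C2O | intermediate
6 | 3-methyl-2,5-dihydro-1-benzoxepine-6,8-diol | Oc1cc(O)c2c(c1)OCC(C)=CC2 | intermediate
7 | 6,8-bis(methoxymethoxy)-3-methyl-2,5-dihydro-1-benzoxepine | COCOc1cc(OCOC)c2c(c1)OCC(C)=CC2 | intermediate
8 | 3-(3,4-dihydroxyphenyl)propanoic acid | O=C(O)CCc1ccc(O)c(O)c1 | starting material
9 | 3-(3,4-dihydroxyphenyl)-N-methoxy-N-methylpropanamide | CON(C)C(=O)CCc1ccc(O)c(O)c1 | intermediate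
10 | 3-[3,4-bis(methoxymethoxy)phenyl]-N-methoxy-N-methylpropanamide | CON(C)C(=O)CCc1ccc(OCOC)c(OCOC)c1 | intermediate
11 | [6,8-bis(methoxymethoxy)-3-methyl-2,5-dihydro-1-benzoxepin-7-yl]lithium | [Li]c1c(OCOC)cc2c(c1OCOC)CC=C(C)CO2 | intermediate
12 | 3-[3,4-bis(methoxymethoxy)phenyl]-1-[6,8-bis(methoxymethoxy)-3-methyl-2,5-dihydro-1-benzoxepin-7-yl]propan-1-one | CC1=CCc2c(cc(OCOC)c(C(=O)CCc3ccc(OCOC)c(OCOC)c3)c2OCOC)OC1 | intermediate
13 | 3-(3,4-dihydroxyphenyl)-1-(6,8-dihydroxy-3-methyl-2,5-dihydro-1-benzoxepin-7-yl)propan-1-one | CC1=CCc2c(cc(O)c(C(=O)CCc3ccc(O)c(O)c3)c2O)OC1 | target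

Total steps: 9. Longest linear sequence: 7 (steps 1, 2, 3, 4, 5, 8, 9).

Steps most likely to fail

Step 3. Ring closure may run through a flanking phenoxide oxygen (five-membered ether formation) instead of through C5a, or intermolecular alkylation may take over. The fallback sets out from 4 and returns at 5. All three hydroxyls are silylated (TBSOTf, 2,6-lutidine, CH2Cl2, −78 °C) to 2-[(2E)-4-chloro-3-methylbut-2-en-1-yl]-1,3,5-tris[(tert-butyldimethylsilyl)oxy]benzene F1. One equivalent of n-Bu4NF is then added slowly (THF, −40 °C) and should cleave the unhindered silyl ether para to the side chain first. That phenoxide cannot reach the allyl system through oxygen, so closure can only take place at C5a (para-phenoxide Ar-3 spirocyclisation), giving 4,8-bis[(tert-butyldimethylsilyl)oxy]-1-(prop-1-en-2-yl)spiro[2.5]octa-4,7-dien-6-one F2, which is not isolated. Further fluoride removes its two silyl enol ethers and a cold AcOH quench gives 5.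

Step 4. Heterolytic opening of the donor–acceptor cyclopropane, or decay of the labile dienone before it rearranges, may compete with the pericyclic shift. The fallback sets out from 1 and returns at 7, building the oxepine by known Claisen and metathesis chemistry. Statistical protection of 1 (MOMCl, 2 equiv, i-Pr2NEt, CH2Cl2) gives 3,5-bis(methoxymethoxy)phenol F3. O-Allylation (allyl bromide, K2CO3, acetone) gives 1-(allyloxy)-3,5-bis(methoxymethoxy)benzene F4. Aromatic Claisen rearrangement (N,N-diethylaniline, 190 °C) gives 2-allyl-3,5-bis(methoxymethoxy)phenol F5, a single isomer by symmetry. O-Alkylation with 3-chloro-2-methylprop-1-ene (K2CO3, NaI, DMF) gives 2-allyl-1,5-bis(methoxymethoxy)-3-[(2-methylprop-2-en-1-yl)oxy]benzene F6. Ring-closing metathesis with second-generation Grubbs catalyst RuCl2(=CHPh)(H2IMes)(PCy3) (CH2Cl2, 40 °C) then closes the C3=C4 alkene and gives 7.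

Step 1. The unprotected triol may be allylated more than once, react at oxygen, or take up the epoxide at its substituted carbon. The fallback sets out from 2 and returns at 3. Formal 1,4-addition of HCl to 2 (TiCl4, CH2Cl2, −78 °C, aqueous work-up) gives (2E)-4-chloro-2-methylbut-2-en-1-ol F7. This chloride is used for the classical C-alkylation of excess 1 in aqueous KOH at 0 °C, which gives 3 without a transition metal.

Further compounds
F1 | step 3 | 2-[(2E)-4-chloro-3-methylbut-2-en-1-yl]-1,3,5-tris[(tert-butyldimethylsilyl)oxy]benzene | ClC/C(C)=C/Cc1c(O[Si](C)(C)C(C)(C)C)cc(O[Si](C)(C)C(C)(C)C)cc1O[Si](C)(C)C(C)(C)C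
F2 | step 3 | 4,8-bis[(tert-butyldimethylsilyl)oxy]-1-(prop-1-en-2-yl)spiro[2.5]octa-4,7-dien-6-one (racemic) | C=C(C)C1CC12C(O[Si](C)(C)C(C)(C)C)=CC(=O)C=C2O[Si](C)(C)C(C)(C)C
F3 | step 4 | 3,5-bis(methoxymethoxy)phenol | COCOc1cc(O)cc(OCOC)c1
F4 | step 4 | 1-(allyloxy)-3,5-bis(methoxymethoxy)benzene | C=CCOc1cc(OCOC)cc(OCOC)c1
F5 | step 4 | 2-allyl-3,5-bis(methoxymethoxy)phenol | C=CCc1c(O)cc(OCOC)cc1OCOC
F6 | step 4 | 2-allyl-1,5-bis(methoxymethoxy)-3-[(2-methylprop-2-en-1-yl)oxy]benzene | C=CCc1c(OCC(C)=C)cc(OCOC)cc1OCOC
F7 | step 1 | (2E)-4-chloro-2-methylbut-2-en-1-ol | OC/C(C)=C/CCl
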